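All constants are made up.

The step to X2 outruns the step to X.Z at the start of a batch, so the flasks must be ranked by how far each shifts that balance.

    X + Z → X.Z, rate k1*[X]*[Z]^1.5 (k1 = 0.094 M⁻¹·⁵ s⁻¹)
    2 X → X2 (k2 = 0.19 M⁻¹ s⁻¹)

| setting | gamma | theta | eta | zeta |
|---|---|---|---|---|
| X | 0.10 M (fed, over 1.5 min) | 0.10 M | 0.10 M | 0.10 M (fed, over 10 s) |
| Z | 0.200 M | 0.200 M | 0.200 M (fed, over 1.5 min) | 0.200 M |
| time | 2.0 min | 2.0 min | 2.0 min | 2.0 min |
| remark | all else is in the flask from the start; the feed brings no volume worth counting | everything together at the start | all else is in the flask from the start; the feed brings no volume worth counting | all else is in the flask from the start; the feed brings no volume worth counting |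

- in percentages every species weighs as the X in it: one X2 counts as two
- a doubled species enters its step squared and goes two at a time
- run time (gamma): 2.0 min

- which flask leads in share of X.Z in X.Z plus X2 ("all alike" within 1.5 percentage points) (gamma / theta / eta / zeta / all alike)
- share of X.Z in X.Z plus X2 at the end, gamma
- share of X.Z in X.Z plus X2 at the end, theta
- share of X.Z in X.Z plus X2 at the end, eta
- share of X.Z in X.Z plus X2 at the end, zeta

I divide the X entering X.Z by the X going into X2 at one moment, which gives the split number S, the first rate over twice the second, 0.221 at the full charges; it is a selectivity factor. It rises with c(Z) and falls with c(X), the momentary share is S over one plus S, and S of one is the symmetric case, half each way.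

I hold c(Z) at its charge. Theta then starts at 18.1% and climbs as X falls, reaching 37.8% only when X is gone, S·ln(one plus one over S).

In gamma, X rises towards the level where feed balances both losses, 0.0441 M. There S is 0.501, higher than at the start of theta, a share of 33.4%, and lower c(X) before that level gives a higher share, so I put gamma first.

One number with fixed c(Z) fails for eta, where c(Z) and so S start at zero while the first half-life of X by dimerisation, 26.3 s, is shorter than the feed; I put eta last. Zeta's feed is shorter than that half-life, so I place zeta beside theta.

The forecast names gamma, with 36.5%, 32%, 14% and 33% for gamma, theta, eta and zeta, since “feeding X slowly holds X down and favours X.Z”.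

The flasks end at 36.4%, 30.7%, 13.1% and 31.5% in that order, and gamma leads. Gamma stands above its held share, and theta stands below its ceiling. A neighbour of gamma charged with 0.025 M of X holds X at 0.0181 M by the same reckoning, so S is 1.22 and the held share 54.9%. That neighbour ends at 64.9%, again above its held share, with 40.9% of its X still there at 2.00 min.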